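(All runs stem from a simulated flask from invented constants, and the scatter is random.)

Start by counting what each step does to cX minus cG, both in percent of the G charged. Making one X uses one Z and one G, so the difference rises by two. Making one D takes one X and one G, so the difference stays put. The flask opens at minus 100 and climbs by twice the Z used. Once Z, the limiting reagent, is used up, the difference freezes at twice its equivalents less the whole: the gap, 20.0%. From then on, X equals the gap plus whatever G remains.

| setting | north-east | north | south | beta | epsilon | delta | zeta |
|---|---|---|---|---|---|---|---|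
| G | 1 M | 1 M | 0.50 M | 1.0 M | 1.0 M | 1.0 M | 1.0 M |
| Z | 0.60 equiv | 0.60 equiv | 0.60 equiv | 0.600 equiv | 0.600 equiv | 0.600 equiv | 0.600 equiv |
| L | 1.4 mol% | 2.2 mol% | 1 mol% | 1 mol% | 1 mol% | 1 mol% | 1 mol% |
| temperature | 85 °C | 112 °C | 85 °C | 135 °C | 105 °C | 90 °C | 120 °C |
| remark | run made earlier | run made earlier | run made earlier |  |  |  |  |
| time |  |  |  | 1.0 h | 1.0 h | 1.0 h | 1.0 h |

- north-east (time / h: X / %, G / %): 0.833: 22, 73; 1.33: 30, 55; 2.00: 45, 41; 4.00: 43, 21; 6.00: 41, 19; 10.0: 28, 10
- north (time / h: X / %, G / %): 0.167: 36, 45; 0.500: 38, 19; 0.833: 34, 14; 1.33: 28, 7; 2.00: 26, 4; 2.50: 23, 0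
- south (time / h: X / %, G / %): 0.833: 9, 87; 1.50: 17, 77; 3.00: 28, 62; 5.00: 39, 44; 10.0: 40, 21

(readings scatter by 1.5 percentage points)

1. the flask that comes out highest in amount of X, in percent of the G charged, or "all alike" when all lie within 1.5 percentage points (beta / epsilon / delta / zeta / all alike)
2. X at the end, in percent of the G charged, beta
3. X at the end, in percent of the G charged, epsilon
4. X at the end, in percent of the G charged, delta
5. X at the end, in percent of the G charged, zeta

- a species is counted by the G in it: one D counts as two
- steps that have been proposed: G + L <-> E; Z + E -> J; J <-> L + X; G + X -> D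

Test the gap on the last readings: north gives 23 percentage points, north-east 18 points, south 19 points. Each reading carries 1.5 points, and a difference of two carries more, so these stand with it. Object that E and J also hold G and Z. They hold at most the charge of L, 1 mol% in beta, so the shift stays inside the scatter.

Object next that the gap needs Z spent within the hour. The same count gives the Z used in north at 0.500 h: 59.5% of the G charged, against a charge of 0.60 equiv, so within the scatter of the readings Z in north is used up by then. North had twice the L of beta. But per unit of L, and read from scattered readings, the logarithm of G fell 8.05 times as fast up to the first reading of north as up to that of north-east, between 85 °C and 112 °C, and beta is hotter. So expect Z spent early in beta.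

Object last that the gap still leaves the G open. After Z was spent, G in north fell at 1.04 h⁻¹, and beta at 135 °C should go faster. So put X in beta at the gap, 20.0%; any G still there adds to it. For delta and epsilon the hour may end with Z unspent, and then the gap says nothing.

The forecast gives 19% for beta (13% to 25%), a point from this reckoning. It gives 39% for epsilon (33% to 44%), 27% for delta (23% to 32%) and 25% for zeta (19% to 32%). It names epsilon highest, on the ground that “This side step has the higher barrier, so heat favours D”.

The flasks give 20.1% for beta, 37.5% for epsilon, 25.5% for delta and 24.8% for zeta, with epsilon highest, each inside its range.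

    G + L ⇌ E (K = 1.10 L mol⁻¹, k = 0.0120 L mol⁻¹ s⁻¹, Ea = 82.0 kJ mol⁻¹, ΔH = −17.0 kJ mol⁻¹)
    Z + E → J (k = 12.0 L mol⁻¹ s⁻¹, Ea = 50.0 kJ mol⁻¹)
    J ⇌ L + X (K = 23.0 M, k = 0.0820 s⁻¹, Ea = 106 kJ mol⁻¹, ΔH = −90.0 kJ mol⁻¹)
    G + X → D (k = 1.40 × 10⁻⁴ L mol⁻¹ s⁻¹, Ea = 101 kJ mol⁻¹)
    (constants at 90 °C)

At 1.00 h, beta holds G 0.256% and X 20.1% with Z 0%, a difference of 20 points, on the gap. Its X stands low mainly because of G + X → D: with that step struck out, beta keeps 59.6%. The forecast for beta turns wrong with a change of temperature: repeated at 110 °C, all amounts and the time held, that flask gives 33.1%, above the forecast's high end of 25%.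

Take beta with 0.150 equiv of Z. The gap is −70.0%, so X should reach nothing with G stopping at 70.0%. That flask gives X 0% and G 70%.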